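Retrosynthesis: the arylglycerol is cut at the C8''–O(ring B) ether and the C7''–C8'' aldol bond; the furofuran at the C7–O–C9' ether, at C7'–C8' (carbene C–H insertion), at the O9–C7' benzyl ether bond and at C7–C8 (aldol).
Enabling feature: C7' lies 1,5 to C8' along C8'–C8–C9–O9–C7', and its C–H bond is benzylic to ring C and alpha to O9, so a carbene at C8' of the C7/C9' lactone can insert there and close the O9 tetrahydrofuran.
Forward: aldol/lactonisation gives the lactone ring, then the syringylmethyl ether and diazo transfer, then Rh2(OAc)4 insertion closes the O9 tetrahydrofuran; the lactone is reduced, C7' is equilibrated while the molecule is monocyclic, and a mesylate displacement closes the second tetrahydrofuran.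
The ring B phenol is then freed and extended by an aryloxyacetyl imide anti-aldol, reduction and hydrogenolysis.
Stereochemistry: C7/C8 from an (R)-oxazolidinone syn aldol; C8' from the enforced cis fusion of the insertion; C7' by thermodynamic epimerisation to the 2,3-trans tetrahydrofuran (the insertion itself is expected to place the aryl group 7'-endo); C7''/C8'' from an (S)-oxazolidinone magnesium anti-aldol.

Key step: step 11

Remark: lignan numbering is used (C7–C9 on the ring B side of the furofuran, primed on the ring C side, double-primed in the arylglycerol); O-benzylvanillin, methyl 4-chloro-4-oxobutanoate and both enantiomers of 4-benzyl-1,3-oxazolidin-2-one are taken as purchased, and the insertion is assumed, by analogy with related diazo lactones, to favour the 7'-endo epimer, which step 14 corrects.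

Step 1
Reactants: 1 vanillin
Product: 2 4-formyl-2-methoxyphenyl 4-methylbenzenesulfonate (vanillin tosylate)
Conditions: TsCl (1.1 equiv), Et3N, DMAP (cat.), CH2Cl2, 0 °C to rt
Reagents that add atoms: 4-methylbenzenesulfonyl chloride, Cc1ccc(cc1)S(=O)(=O)Cl
Why: Base-mediated O-sulfonylation of a phenol; the electron-poor tosyloxyaryl ring later keeps the C7–O bond from ionising under the acid of step 14 and is cleaved by hydroxide in step 17.

Step 2
Reactants: 3 (R)-4-benzyl-1,3-oxazolidin-2-one; 4 methyl 4-chloro-4-oxobutanoate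
Product: 5 methyl 4-[(4R)-4-benzyl-2-oxo-1,3-oxazolidin-3-yl]-4-oxobutanoate
Conditions: n-BuLi, THF, −78 °C; then 4, −78 to 0 °C
Reagents that add atoms: none
Why: N-Acylation of the lithiated Evans oxazolidinone by an acid chloride, which is far more electrophilic than the methyl ester at the other chain end.

Step 3
Reactants: 5 succinyl imide; 2 vanillin tosylate
Product: 7 (4R)-4-benzyl-3-{[(2R,3R)-2-(3-methoxy-4-tosyloxyphenyl)-5-oxotetrahydrofuran-3-yl]carbonyl}-1,3-oxazolidin-2-one (trans lactone imide), via syn-aldol adduct 6 (not isolated)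
Conditions: Bu2BOTf, i-Pr2NEt, CH2Cl2, 0 °C; 2, −78 to 0 °C; pH 7 buffer, MeOH, H2O2; then TsOH·H2O (cat.), CH2Cl2, rt
Reagents that add atoms: none
Why: Evans syn aldol followed by lactonisation: the (Z)-dibutylboron enolate of the imide adds to 2 through a Zimmerman–Traxler chair on the face away from the benzyl group of the (R)-auxiliary, which sets C7 (R) and C8 in a syn relationship, and acid-catalysed attack of the C7 hydroxyl on the methyl ester then gives the 4,5-trans gamma-lactone.

Step 4
Reactants: 7 trans lactone imide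
Product: 8 (2R,3R)-2-(3-methoxy-4-tosyloxyphenyl)-5-oxotetrahydrofuran-3-carboxylic acid
Conditions: LiOH, H2O2, THF/H2O, 0 °C; Na2SO3; 1 M HCl
Reagents that add atoms: hydrogen peroxide, OO
Why: LiOOH attacks the exocyclic imide carbonyl selectively (standard Evans auxiliary cleavage), sulfite reduces the peracid, and any opened lactone re-closes on acidification with the trans arrangement at C7/C8 retained.

Step 5
Reactants: 8 lactone acid
Product: 9 (4S,5R)-4-(hydroxymethyl)-5-(3-methoxy-4-tosyloxyphenyl)dihydrofuran-2(3H)-one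
Conditions: BH3·SMe2, THF, 0 °C to rt; MeOH quench
Reagents that add atoms: none
Why: Borane reduces a free carboxylic acid through its acyloxyborane much faster than it reduces a lactone or an aryl sulfonate (chemoselective acid reduction).

Step 6
Reactants: 10 syringaldehyde
Product: 11 4-(benzyloxy)-3,5-dimethoxybenzaldehyde
Conditions: BnBr, K2CO3, DMF, 60 °C
Reagents that add atoms: benzyl bromide, BrCc1ccccc1
Why: Williamson O-alkylation of the hindered but acidic syringyl phenol.

Step 7
Reactants: 11 4-(benzyloxy)-3,5-dimethoxybenzaldehyde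
Product: 12 [4-(benzyloxy)-3,5-dimethoxyphenyl]methanol
Conditions: NaBH4, MeOH, 0 °C
Reagents that add atoms: none
Why: Borohydride reduction of an aryl aldehyde to the benzylic alcohol.

Step 8
Reactants: 12 [4-(benzyloxy)-3,5-dimethoxyphenyl]methanol
Product: 13 4-(benzyloxy)-3,5-dimethoxybenzyl 2,2,2-trichloroacetimidate
Conditions: Cl3CCN, DBU (cat.), CH2Cl2, 0 °C
Reagents that add atoms: trichloroacetonitrile, ClC(Cl)(Cl)C#N
Why: Base-catalysed addition of the alcohol to trichloroacetonitrile (trichloroacetimidate formation), which is reliable for electron-rich benzylic alcohols.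

Step 9
Reactants: 9 hydroxymethyl lactone; 13 syringyl-type trichloroacetimidate
Product: 14 (4S,5R)-4-{[(4-benzyloxy-3,5-dimethoxybenzyl)oxy]methyl}-5-(3-methoxy-4-tosyloxyphenyl)dihydrofuran-2(3H)-one
Conditions: TfOH (5 mol%), 4 Å molecular sieves, CH2Cl2, 0 °C
Reagents that add atoms: none
Why: Acid-catalysed trichloroacetimidate benzylation transfers the stabilised syringylmethyl cation to the primary alcohol without ever forming an alkoxide, so base-induced translactonisation of the beta-hydroxymethyl lactone is avoided.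

Step 10
Reactants: 14 ether lactone
Product: 16 (4S,5R)-3-diazo-4-{[(4-benzyloxy-3,5-dimethoxybenzyl)oxy]methyl}-5-(3-methoxy-4-tosyloxyphenyl)dihydrofuran-2(3H)-one, via trifluoroacetyl lactone 15 (not isolated)
Conditions: LiN(SiMe3)2, THF, −78 °C; CF3CO2CH2CF3; aqueous HCl work-up; then MsN3, Et3N, H2O (1 equiv), MeCN, rt
Reagents that add atoms: methanesulfonyl azide, CS(=O)(=O)N=[N+]=[N-]; 2,2,2-trifluoroethyl trifluoroacetate, FC(F)(F)COC(=O)C(F)(F)F (its atoms remain only in 15)
Why: Deacylative Regitz diazo transfer: Claisen trifluoroacetylation of the lactone lithium enolate at C8' activates that carbon for diazo transfer from MsN3, the trifluoroacetyl group then leaving as the N-sulfonyl amide, while C8 carries no beta leaving group and is untouched.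

Step 11
Reactants: 16 alpha-diazo lactone
Product: 17 cis-fused furofuranone (7R,8S,7'S,8'R) with the lactone carbonyl at C9', the ring B aryl exo at C7 and the ring C aryl endo at C7'
Conditions: Rh2(OAc)4 (2 mol%), CH2Cl2, 40 °C, slow addition of 16 (high dilution)
Reagents that add atoms: none
Why: Rh2(OAc)4 expels N2 from 16 and the electrophilic rhodium carbene at C8' inserts into the C7'–H bond in one concerted three-centre step (hydride shift to carbon with simultaneous C7'–C8' bond formation), the bond being activated by O9 and by the electron-rich ring C. The closest known reaction type is the dirhodium-catalysed intramolecular 1,5 C–H insertion of alpha-diazo-gamma-butyrolactones into benzylic ether C–H bonds. The new tetrahydrofuran (C8', C8, C9, O9, C7') closes as a five-membered ring through the 1,5-insertion mode and can only be cis-fused to the lactone, so C8' is set by the existing C8 centre through the tether. At C7' the aryl group should turn away from the carboxylate wall of the dirhodium core and end cis to the lactone carbonyl (7'-endo, S); this centre is therefore corrected in step 14 and either epimer can be carried on. The step needs insertion to beat 1,2-hydride migration from C8–H (butenolide) and carbene dimerisation, which the doubly activated and geometrically ideal C7'–H bond, the ring-constrained C8–H and slow addition at high dilution should secure. The other C–H bonds (C9–H2, the OCH2Ph and OMe groups) would give strained small rings or lie out of reach.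

Step 12
Reactants: 17 7'-endo furofuranone
Product: 18 all-cis tetrahydrofuran diol (7R,8S,7'S,8'S): 2-(4-benzyloxy-3,5-dimethoxyphenyl)-3-(hydroxymethyl)-4-[(R)-hydroxy(3-methoxy-4-tosyloxyphenyl)methyl]tetrahydrofuran
Conditions: LiBH4, THF, 0 °C to rt
Reagents that add atoms: none
Why: LiBH4 reduces the lactone to the 1,4-diol and leaves the aryl sulfonate, the benzyl ethers and every stereocentre untouched, which makes the remaining tetrahydrofuran monocyclic.

Step 13
Reactants: 18 all-cis diol
Product: 19 all-cis diacetate (O7 and O9' acetylated)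
Conditions: Ac2O, pyridine, DMAP (cat.), CH2Cl2, rt
Reagents that add atoms: acetic anhydride, CC(=O)OC(C)=O
Why: Pyridine/DMAP acetylation caps O7 and O9' so that neither can capture the C7' cation in the next step.

Step 14
Reactants: 19 all-cis diacetate
Product: 20 2,3-trans-3,4-cis diacetate (7R,8S,7'R,8'S)
Conditions: BF3·OEt2 (0.3 equiv), CH2Cl2, −20 to 0 °C
Reagents that add atoms: none
Why: Lewis acid-promoted C2 epimerisation of a 2-aryltetrahydrofuran: BF3 reversibly ionises the benzylic C7'–O9 bond (cation stabilised by the trialkoxyaryl ring C, whereas C7–OAc on the tosyloxyaryl ring B does not ionise), and re-closure under thermodynamic control should move the aryl group from the strained all-cis arrangement to the 2,3-trans one, that is to the 7'R configuration of the target.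

Step 15
Reactants: 20 2,3-trans diacetate
Product: 21 2,3-trans-3,4-cis tetrahydrofuran diol (7R,8S,7'R,8'S)
Conditions: K2CO3 (0.2 equiv), MeOH, 0 °C
Reagents that add atoms: none
Why: Zemplén-type transesterification removes both acetates under conditions too mild to cleave the aryl tosylate.

Step 16
Reactants: 21 2,3-trans diol
Product: 23 furofuran tosylate (7R,8S,7'R,8'S) with both aryl groups exo, via primary mesylate 22 (not isolated)
Conditions: MsCl (1.05 equiv), pyridine, 0 °C, then 40 °C
Reagents that add atoms: methanesulfonyl chloride, CS(=O)(=O)Cl (its atoms remain only in 22)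
Why: Selective mesylation of the primary C9' hydroxyl is followed by intramolecular Williamson displacement by the C7 hydroxyl (5-exo-tet), which closes the second tetrahydrofuran with retention at C7 because no bond to C7 is broken, the cis fusion being preset by C8 and C8'.

Step 17
Reactants: 23 furofuran tosylate
Product: 24 furofuran phenol (ring B 4-OH free, ring C benzyl ether kept)
Conditions: KOH, MeOH/THF/H2O, 65 °C; 1 M HCl to pH 6
Reagents that add atoms: none
Why: Hydroxide attacks sulfur of the aryl sulfonate (S–O cleavage) and frees the ring B phenol, while the furofuran and the benzyl ether are stable to base.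

Step 18
Reactants: 25 (S)-4-benzyl-1,3-oxazolidin-2-one
Product: 26 (S)-4-benzyl-3-(bromoacetyl)-1,3-oxazolidin-2-one
Conditions: n-BuLi, THF, −78 °C; BrCH2COBr
Reagents that add atoms: bromoacetyl bromide, BrCC(Br)=O
Why: N-Acylation of the lithiated (S)-oxazolidinone by the acyl bromide, which reacts much faster than the alkyl bromide.

Step 19
Reactants: 24 furofuran phenol; 26 (S)-bromoacetyl imide
Product: 27 ring B aryloxyacetyl (S)-oxazolidinone imide
Conditions: Cs2CO3, MeCN, 0 °C to rt
Reagents that add atoms: none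
Why: SN2 displacement of the alpha-bromo imide by the caesium phenoxide (Williamson ether synthesis) gives the aryloxyacetyl imide.

Step 20
Reactants: 27 aryloxyacetyl imide; 28 4-(benzyloxy)-3-methoxybenzaldehyde (O-benzylvanillin)
Product: 30 anti-aldol adduct (2R,3R in the propanoyl chain; C8'' aryloxy and C7'' hydroxyl anti), via trimethylsilyl ether 29 (not isolated)
Conditions: MgCl2 (20 mol%), Et3N, Me3SiCl, EtOAc, rt; then HF·pyridine, THF/pyridine, 0 °C
Reagents that add atoms: chlorotrimethylsilane, C[Si](C)(C)Cl (its atoms remain only in 29)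
Why: Magnesium halide-catalysed Evans anti-aldol of an N-acyloxazolidinone with a non-enolisable aromatic aldehyde: soft enolisation gives the chelated (Z)-magnesium enolate, which should react on the face away from the benzyl group of the (S)-auxiliary through a boat transition state to set the C8'' aryloxy and C7'' hydroxyl groups anti (the erythro 7''R,8''S pattern after reduction), the aldolate being trapped as its silyl ether and desilylated by buffered HF.

Step 21
Reactants: 30 anti-aldol adduct
Product: 31 di-O-benzyl derivative of the target (erythro 7''R,8''S diol)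
Conditions: NaBH4, THF/H2O (4:1), 0 °C to rt
Reagents that add atoms: none
Why: Borohydride reduction of the N-acyloxazolidinone in wet THF releases the primary alcohol and the auxiliary without epimerising C8''.

Step 22
Reactants: 31 di-O-benzyl derivative of the target
Product: 32 target
Conditions: H2 (1 atm), Pd/C (10 wt% Pd), EtOAc/EtOH, rt
Reagents that add atoms: none
Why: Hydrogenolysis of the two aryl benzyl ethers over palladium under neutral conditions and at low pressure is faster than cleavage of the benzylic C–O bonds of the furofuran and of the C7'' carbinol.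

Compound list
1 | vanillin | COc1cc(C=O)ccc1O | starting material
2 | 4-formyl-2-methoxyphenyl 4-methylbenzenesulfonate | COc1cc(C=O)ccc1OS(=O)(=O)c1ccc(C)cc1 | intermediate
3 | (R)-4-benzyl-1,3-oxazolidin-2-one | O=C1N[C@H](Cc2ccccc2)CO1 | starting material
4 | methyl 4-chloro-4-oxobutanoate | COC(=O)CCC(Cl)=O | starting material
5 | methyl 4-[(4R)-4-benzyl-2-oxo-1,3-oxazolidin-3-yl]-4-oxobutanoate | COC(=O)CCC(=O)N1[C@H](Cc2ccccc2)COC1=O | intermediate
6 | methyl (3R,4R)-3-{[(4R)-4-benzyl-2-oxo-1,3-oxazolidin-3-yl]carbonyl}-4-hydroxy-4-(3-methoxy-4-tosyloxyphenyl)butanoate (syn-aldol adduct) | COc1cc([C@H](O)[C@@H](CC(=O)OC)C(=O)N2[C@H](Cc3ccccc3)COC2=O)ccc1OS(=O)(=O)c1ccc(C)cc1 | intermediate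
7 | (4R)-4-benzyl-3-{[(2R,3R)-2-(3-methoxy-4-tosyloxyphenyl)-5-oxotetrahydrofuran-3-yl]carbonyl}-1,3-oxazolidin-2-one | COc1cc([C@@H]2OC(=O)C[C@H]2C(=O)N2[C@H](Cc3ccccc3)COC2=O)ccc1OS(=O)(=O)c1ccc(C)cc1 | intermediate
8 | (2R,3R)-2-(3-methoxy-4-tosyloxyphenyl)-5-oxotetrahydrofuran-3-carboxylic acid | COc1cc([C@@H]2OC(=O)C[C@H]2C(=O)O)ccc1OS(=O)(=O)c1ccc(C)cc1 | intermediate
9 | (4S,5R)-4-(hydroxymethyl)-5-(3-methoxy-4-tosyloxyphenyl)dihydrofuran-2(3H)-one | COc1cc([C@@H]2OC(=O)C[C@H]2CO)ccc1OS(=O)(=O)c1ccc(C)cc1 | intermediate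
10 | syringaldehyde | COc1cc(C=O)cc(OC)c1O | starting material
11 | 4-(benzyloxy)-3,5-dimethoxybenzaldehyde | COc1cc(C=O)cc(OC)c1OCc1ccccc1 | intermediate
12 | [4-(benzyloxy)-3,5-dimethoxyphenyl]methanol | COc1cc(CO)cc(OC)c1OCc1ccccc1 | intermediate
13 | 4-(benzyloxy)-3,5-dimethoxybenzyl 2,2,2-trichloroacetimidate | COc1cc(COC(=N)C(Cl)(Cl)Cl)cc(OC)c1OCc1ccccc1 | intermediate
14 | (4S,5R)-4-{[(4-benzyloxy-3,5-dimethoxybenzyl)oxy]methyl}-5-(3-methoxy-4-tosyloxyphenyl)dihydrofuran-2(3H)-one | COc1cc([C@@H]2OC(=O)C[C@H]2COCc2cc(OC)c(OCc3ccccc3)c(OC)c2)ccc1OS(=O)(=O)c1ccc(C)cc1 | intermediate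
15 | 3-trifluoroacetyl derivative of 14 (C8' enolisable, configuration there undefined) | COc1cc([C@@H]2OC(=O)C(C(=O)C(F)(F)F)[C@H]2COCc2cc(OC)c(OCc3ccccc3)c(OC)c2)ccc1OS(=O)(=O)c1ccc(C)cc1 | intermediate
16 | (4S,5R)-3-diazo-4-{[(4-benzyloxy-3,5-dimethoxybenzyl)oxy]methyl}-5-(3-methoxy-4-tosyloxyphenyl)dihydrofuran-2(3H)-one | COc1cc([C@@H]2OC(=O)C(=[N+]=[N-])[C@H]2COCc2cc(OC)c(OCc3ccccc3)c(OC)c2)ccc1OS(=O)(=O)c1ccc(C)cc1 | intermediate
17 | cis-fused furofuranone (7R,8S,7'S,8'R), C9' lactone carbonyl, ring B aryl exo at C7, ring C aryl endo at C7' | COc1cc([C@@H]2OC(=O)[C@@H]3[C@H]2CO[C@@H]3c2cc(OC)c(OCc3ccccc3)c(OC)c2)ccc1OS(=O)(=O)c1ccc(C)cc1 | intermediate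
18 | all-cis tetrahydrofuran diol (7R,8S,7'S,8'S) | COc1cc([C@H](O)[C@@H]2CO[C@H](c3cc(OC)c(OCc4ccccc4)c(OC)c3)[C@@H]2CO)ccc1OS(=O)(=O)c1ccc(C)cc1 | intermediate
19 | all-cis tetrahydrofuran diacetate (7R,8S,7'S,8'S) | COc1cc([C@H](OC(C)=O)[C@@H]2CO[C@H](c3cc(OC)c(OCc4ccccc4)c(OC)c3)[C@@H]2COC(C)=O)ccc1OS(=O)(=O)c1ccc(C)cc1 | intermediate
20 | 2,3-trans-3,4-cis tetrahydrofuran diacetate (7R,8S,7'R,8'S) | COc1cc([C@H](OC(C)=O)[C@@H]2CO[C@@H](c3cc(OC)c(OCc4ccccc4)c(OC)c3)[C@@H]2COC(C)=O)ccc1OS(=O)(=O)c1ccc(C)cc1 | intermediate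
21 | 2,3-trans-3,4-cis tetrahydrofuran diol (7R,8S,7'R,8'S) | COc1cc([C@H](O)[C@@H]2CO[C@@H](c3cc(OC)c(OCc4ccccc4)c(OC)c3)[C@@H]2CO)ccc1OS(=O)(=O)c1ccc(C)cc1 | intermediate
22 | C9' methanesulfonate of 21 | COc1cc([C@H](O)[C@@H]2CO[C@@H](c3cc(OC)c(OCc4ccccc4)c(OC)c3)[C@@H]2COS(C)(=O)=O)ccc1OS(=O)(=O)c1ccc(C)cc1 | intermediate
23 | furofuran tosylate (7R,8S,7'R,8'S), both aryl groups exo | COc1cc([C@@H]2OC[C@@H]3[C@H]2CO[C@H]3c2cc(OC)c(OCc3ccccc3)c(OC)c2)ccc1OS(=O)(=O)c1ccc(C)cc1 | intermediate
24 | furofuran phenol (ring B 4-OH, ring C 4-OBn) | COc1cc([C@@H]2OC[C@@H]3[C@H]2CO[C@H]3c2cc(OC)c(OCc3ccccc3)c(OC)c2)ccc1O | intermediate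
25 | (S)-4-benzyl-1,3-oxazolidin-2-one | O=C1N[C@@H](Cc2ccccc2)CO1 | starting material
26 | (S)-4-benzyl-3-(bromoacetyl)-1,3-oxazolidin-2-one | O=C(CBr)N1[C@@H](Cc2ccccc2)COC1=O | intermediate
27 | ring B aryloxyacetyl (S)-oxazolidinone imide | COc1cc([C@@H]2OC[C@@H]3[C@H]2CO[C@H]3c2cc(OC)c(OCc3ccccc3)c(OC)c2)ccc1OCC(=O)N1[C@@H](Cc2ccccc2)COC1=O | intermediate
28 | 4-(benzyloxy)-3-methoxybenzaldehyde | COc1cc(C=O)ccc1OCc1ccccc1 | starting material
29 | O7''-trimethylsilyl ether of the anti-aldol adduct | COc1cc([C@@H](O[Si](C)(C)C)[C@H](C(=O)N2[C@@H](Cc3ccccc3)COC2=O)Oc2ccc([C@@H]3OC[C@@H]4[C@H]3CO[C@H]4c3cc(OC)c(OCc4ccccc4)c(OC)c3)cc2OC)ccc1OCc1ccccc1 | intermediate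
30 | anti-aldol adduct (imide, 7''R, C8'' aryloxy anti to 7''-OH) | COc1cc([C@@H](O)[C@H](C(=O)N2[C@@H](Cc3ccccc3)COC2=O)Oc2ccc([C@@H]3OC[C@@H]4[C@H]3CO[C@H]4c3cc(OC)c(OCc4ccccc4)c(OC)c3)cc2OC)ccc1OCc1ccccc1 | intermediate
31 | di-O-benzyl derivative of the target (erythro, 7''R,8''S) | COc1cc([C@@H](O)[C@H](CO)Oc2ccc([C@@H]3OC[C@@H]4[C@H]3CO[C@H]4c3cc(OC)c(OCc4ccccc4)c(OC)c3)cc2OC)ccc1OCc1ccccc1 | intermediate
32 | target | COc1cc([C@@H](O)[C@H](CO)Oc2ccc([C@@H]3OC[C@@H]4[C@H]3CO[C@H]4c3cc(OC)c(O)c(OC)c3)cc2OC)ccc1O | target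

Total step count: 22. Longest linear sequence: 17 steps (1, 3, 4, 5, 9 to 17, 19 to 22).

Steps most likely to fail

Step 11. The carbene may decay by 1,2-hydride migration from C8 (butenolide formation) or by dimerisation faster than it inserts. The fallback makes the C7'–C8' bond by a lactone-enolate aldol instead. It sets out from alcohol 9, which is equilibrated with DBU to the ring-transposed hydroxy lactone F1 (acyl group now on O9, C7 carbinol free) and silylated (TBSOTf, 2,6-lutidine) to the silyl ether F2. The lithium enolate of F2 (LiN(SiMe3)2, THF, −78 °C) adds to aldehyde 11 anti to the C8 substituent and gives the aldol adduct F3 with the C8' configuration of the target. LiBH4 opens the lactone to the triol F4; camphorsulfonic acid then ionises the C7' carbinol and O9 closes the tetrahydrofuran with the aryl group trans to C9', giving the silyl ether F5. Bu4NF returns to the route at diol 21, so steps 9 to 15 are by-passed.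

Step 14. Ionisation at C7' may stall, or the cation may be diverted by acetoxonium capture or elimination before the equilibrium is reached. The fallback sets out from diol 18 and moves the epimerisation behind the ring closure: MsCl/pyridine gives, through the primary mesylate F6, the 7'-epi furofuran F7. F7 is then equilibrated with its diequatorial isomer under acid (HCl in CH2Cl2 or BF3·OEt2), where the tosyloxyaryl ring again keeps C7 fixed. Because the two bicyclic epimers are expected to be close in energy, 23 would be separated and F7 recycled; the route is rejoined at 23.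

Step 20. The alpha-aryloxy magnesium enolate may give poor anti/syn or facial control, since the aryloxy oxygen can change chelation in the transition state. The fallback sets the benzylic centre by inversion instead. It sets out from phenol 24, which is alkylated (Cs2CO3, MeCN) with the (R)-bromoacetyl imide F8 (from 3 and bromoacetyl bromide) to give the aryloxyacetyl imide F9. Its dibutylboron enolate (Bu2BOTf, i-Pr2NEt) adds to 28 in an Evans syn aldol to give the syn adduct F10, with C8'' correct and C7'' epimeric. NaBH4 gives the threo diol F11; a Mitsunobu reaction with 4-nitrobenzoic acid (PPh3, DIAD) esterifies both hydroxyls with inversion at C7'' to give the bis(4-nitrobenzoate) F12, and K2CO3/MeOH returns to the route at erythro diol 31.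

Further compounds
F1 | step 11 | (R)-configured 4-[hydroxy(3-methoxy-4-tosyloxyphenyl)methyl]dihydrofuran-2(3H)-one (ring-transposed lactone, 7R,8S) | O[C@@H](c1ccc(OS(=O)(=O)c2ccc(C)cc2)c(OC)c1)[C@@H]1COC(=O)C1
F2 | step 11 | O7-tert-butyldimethylsilyl ether of F1 | CC(C)(C)[Si](C)(C)O[C@@H](c1ccc(OS(=O)(=O)c2ccc(C)cc2)c(OC)c1)[C@@H]1COC(=O)C1
F3 | step 11 | aldol adduct of F2 with 11 (C8' substituent trans to the C8 substituent, C7' carbinol as a mixture) | CC(C)(C)[Si](C)(C)O[C@@H](c1ccc(OS(=O)(=O)c2ccc(C)cc2)c(OC)c1)[C@@H]1COC(=O)[C@H]1C(O)c1cc(OC)c(OCc2ccccc2)c(OC)c1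
F4 | step 11 | triol from reduction of F3 (C9-OH, C9'-OH, C7'-OH; C7-OTBS) | CC(C)(C)[Si](C)(C)O[C@@H](c1ccc(OS(=O)(=O)c2ccc(C)cc2)c(OC)c1)[C@H](CO)[C@@H](CO)C(O)c1cc(OC)c(OCc2ccccc2)c(OC)c1
F5 | step 11 | O7-tert-butyldimethylsilyl ether of diol 21 | COc1cc([C@H](O[Si](C)(C)C(C)(C)C)[C@@H]2CO[C@@H](c3cc(OC)c(OCc4ccccc4)c(OC)c3)[C@@H]2CO)ccc1OS(=O)(=O)c1ccc(C)cc1
F6 | step 14 | C9' methanesulfonate of all-cis diol 18 | COc1cc([C@H](O)[C@@H]2CO[C@H](c3cc(OC)c(OCc4ccccc4)c(OC)c3)[C@@H]2COS(C)(=O)=O)ccc1OS(=O)(=O)c1ccc(C)cc1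
F7 | step 14 | 7'-epi furofuran tosylate (7R,8S,7'S,8'S; ring C aryl endo) | COc1cc([C@@H]2OC[C@@H]3[C@H]2CO[C@@H]3c2cc(OC)c(OCc3ccccc3)c(OC)c2)ccc1OS(=O)(=O)c1ccc(C)cc1
F8 | step 20 | (R)-4-benzyl-3-(bromoacetyl)-1,3-oxazolidin-2-one | O=C(CBr)N1[C@H](Cc2ccccc2)COC1=O
F9 | step 20 | ring B aryloxyacetyl (R)-oxazolidinone imide | COc1cc([C@@H]2OC[C@@H]3[C@H]2CO[C@H]3c2cc(OC)c(OCc3ccccc3)c(OC)c2)ccc1OCC(=O)N1[C@H](Cc2ccccc2)COC1=O
F10 | step 20 | syn-aldol adduct of F9 with 28 (C7'' epimer of the required pattern) | COc1cc([C@H](O)[C@H](C(=O)N2[C@H](Cc3ccccc3)COC2=O)Oc2ccc([C@@H]3OC[C@@H]4[C@H]3CO[C@H]4c3cc(OC)c(OCc4ccccc4)c(OC)c3)cc2OC)ccc1OCc1ccccc1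
F11 | step 20 | threo diol (7''S,8''S), the C7'' epimer of 31 | COc1cc([C@H](O)[C@H](CO)Oc2ccc([C@@H]3OC[C@@H]4[C@H]3CO[C@H]4c3cc(OC)c(OCc4ccccc4)c(OC)c3)cc2OC)ccc1OCc1ccccc1
F12 | step 20 | bis(4-nitrobenzoate) of 31 (erythro, inverted at C7'') | COc1cc([C@@H](OC(=O)c2ccc(cc2)[N+](=O)[O-])[C@H](COC(=O)c2ccc(cc2)[N+](=O)[O-])Oc2ccc([C@@H]3OC[C@@H]4[C@H]3CO[C@H]4c3cc(OC)c(OCc4ccccc4)c(OC)c3)cc2OC)ccc1OCc1ccccc1
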